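A direct plan would start from the arene: Friedel–Crafts chemistry would give, after a five-step run-up, the racemic 2-tetralone A1; a chiral-amine-mediated Michael/Robinson annulation would add ring A (enone A2) and reductive methylation would give the trans-fused ketone A3.
Ring A would then be cut open again (Baeyer–Villiger oxidation, methanolysis, dehydration), the aryl ethers exchanged for a silyl ether and a triflate (A4), the vinyl group coupled in, and phenol A5 dearomatised with singlet oxygen.
Weak point 1, the asymmetric Michael addition on A1: it would follow five linear steps to a simple racemic ketone, would need a stoichiometric auxiliary, and its quaternary centre would have to be upgraded by recrystallisation.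
Weak point 2, building ring A only to cleave it: annulation, reductive methylation, Baeyer–Villiger oxidation, methanolysis and dehydration would spend five steps to end with one isopropenyl group and one propanoate chain.
Weak point 3, the phenol shuffle around A4: demethylation, site-selective monosilylation of one of two similar phenols, triflation and later desilylation would be four steps that build no bond and rest on a steric differentiation.

**Retrosynthetic overview**

Numbering is that of the target (ring B: C1–C4, C4a, C8a; ring C: C4a, C5–C8, C8a). The C1(methyl)(propanoate)/C2-isopropenyl pair of ring B is read as a ring-opened pinane: (1S,5S)-verbenone 1 already holds C2 with its masked isopropenyl group, conjugate addition anti to the gem-dimethyl bridge sets the quaternary C1 relative to it, and a later cyclobutane fragmentation unveils the isopropenyl group and the C4 methylene.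
Ring C is cut at C6–C7, C4a–C5 and C8–C8a: the ring with C5-vinyl, C6-methyl, C7-oxygen and C8-H is the aromatised form of a dienyl-substituted acetic acid, so it is closed last by an acylative benzannulation of lactone 16.
Order of ring formation: ring B (bought, then unmasked), then ring C; the hydroperoxide is made in the final operation on the phenolate released in the flask from aryl acetate 19.
This removes the run-up and the auxiliary (chiral pool, substrate control), the ring A detour (the seco unit comes from the cyclobutane) and every phenol protecting-group, triflate and cross-coupling step (the vinyl group arrives on the nucleophile).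

Key step: step 8

Remark: (1S,5S)-(−)-verbenone is taken as bought in enantiopure form; the temporary stereocentres at the future C8a and C4a are drawn as expected or left open, because both vanish in step 8.

**Route**

Step 1
Reactants: 1 (1S,5S)-(−)-verbenone; 2 but-3-en-1-ylmagnesium bromide
Product: 4 (1S,4S,5S)-4-(but-3-en-1-yl)-4,6,6-trimethylbicyclo[3.1.1]heptan-2-one, via silyl enol ether 3 (not isolated)
Conditions: 2 (1.5 equiv), CuBr·SMe2 (10 mol%), TMSCl, THF, −78 to −20 °C; then 1 M HCl
Reagents that add atoms: none
Why: Copper-catalysed conjugate addition of the Grignard reagent, accelerated by TMSCl, should deliver the butenyl group to the β-carbon from the face opposite the gem-dimethyl bridge (the usual course of cuprate additions to verbenone), which sets the quaternary carbon (future C1) with its methyl group syn to the bridge, i.e. cis to the future isopropenyl group at C2.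

Step 2
Reactants: 4 (1S,4S,5S)-4-(but-3-en-1-yl)-4,6,6-trimethylbicyclo[3.1.1]heptan-2-one; 5 allyl bromide
Product: 6 (1S,3R,4R,5R)-4-(but-3-en-1-yl)-4,6,6-trimethyl-3-(prop-2-en-1-yl)bicyclo[3.1.1]heptan-2-one
Conditions: LiN(iPr)2, THF, −78 °C; then 5, DMPU, −78 to 0 °C
Reagents that add atoms: none
Why: Enolate alkylation (SN2): C3 is the only enolisable position of 4 because C1 is a bridgehead, so the site of allylation is unambiguous; the allyl group should enter anti to the bridge, but this centre (future C8a) is planarised later.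

Step 3
Reactants: 6 (1S,3R,4R,5R)-4-(but-3-en-1-yl)-4,6,6-trimethyl-3-(prop-2-en-1-yl)bicyclo[3.1.1]heptan-2-one
Product: 7 methyl 3-[(1S,3R,4R,5R)-3-(2-methoxy-2-oxoethyl)-4,6,6-trimethyl-2-oxobicyclo[3.1.1]heptan-4-yl]propanoate
Conditions: O3, NaOH (2.5 M in MeOH), CH2Cl2, −78 °C
Reagents that add atoms: ozone, O=[O+][O-]; methanol, CO
Why: Ozonolysis in methanolic NaOH should convert each terminal alkene directly into a methyl ester (ozone oxidises the methyl hemiacetal of the ozonolysis aldehyde); both arms can be cut in one operation because the isopropenyl group is still masked as the cyclobutane, and no stereocentre is touched apart from harmless epimerisation at C3.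

Step 4
Reactants: 7 methyl 3-[(1S,3R,4R,5R)-3-(2-methoxy-2-oxoethyl)-4,6,6-trimethyl-2-oxobicyclo[3.1.1]heptan-4-yl]propanoate
Product: 9 methyl 3-[(1R,6R)-2-(2-methoxy-2-oxoethyl)-1-methyl-3-oxo-6-(prop-1-en-2-yl)cyclohexyl]propanoate (C2 epimers), via enol acetate 8 (not isolated)
Conditions: BF3·OEt2, Zn(OAc)2, Ac2O, 0 °C to rt; then K2CO3 (cat.), MeOH, 0 °C
Reagents that add atoms: none
Why: Ketone-directed Lewis-acid cyclobutane fragmentation of a 4,4-disubstituted nopinone (retro-Prins-type heterolysis of the C1–C6 bond): the enolate is trapped as enol acetate 8 while the tertiary cation loses a methyl proton to give the isopropenyl group (the isopropylidene isomer is disfavoured next to the quaternary carbon), the configurations of the future C1 and C2 are not involved, and mild methanolysis frees ketone 9.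

Step 5
Reactants: 10 (E)-but-2-enal (crotonaldehyde)
Product: 11 (Z)-2-bromobut-2-enal
Conditions: Br2, CH2Cl2, 0 °C; then Et3N, 0 °C to rt
Reagents that add atoms: bromine, BrBr
Why: Bromine addition to the enal and amine-induced E1cB loss of HBr (bromination–dehydrobromination) should give the α-bromo enal as the favoured isomer with CHO and methyl trans.

Step 6
Reactants: 11 (Z)-2-bromobut-2-enal
Product: 12 (3Z)-3-bromopenta-1,3-diene
Conditions: Ph3PCH3Br, KOtBu, THF, 0 °C; then 11, −78 °C to rt (used as a solution)
Reagents that add atoms: methyltriphenylphosphonium bromide, C[P+](c1ccccc1)(c1ccccc1)c1ccccc1.[Br-]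
Why: Wittig methylenation of the aldehyde with the non-stabilised ylide builds the vinyl group and leaves the geometry of the bromoalkene unchanged.

Step 7
Reactants: 9 methyl 3-[(1R,6R)-2-(2-methoxy-2-oxoethyl)-1-methyl-3-oxo-6-(prop-1-en-2-yl)cyclohexyl]propanoate (C2 epimers); 12 (3Z)-3-bromopenta-1,3-diene
Product: 16 methyl 3-[(4R,5R)-4-methyl-2-oxo-7a-[(3Z)-penta-1,3-dien-3-yl]-5-(prop-1-en-2-yl)octahydro-1-benzofuran-4-yl]propanoate (cis ring fusion expected; C3a/C7a left open), via dienyllithium 13 (not isolated), via organocerium reagent 14 (not isolated), via cerium alkoxide 15 (not isolated)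
Conditions: 12, t-BuLi (2 equiv), Et2O, −78 °C; CeCl3, THF, −78 °C; then 9, −78 to 0 °C; aq. NH4Cl, rt
Reagents that add atoms: none
Why: Bromine–lithium exchange (retention of alkene geometry), transmetallation to the weakly basic organocerium reagent and 1,2-addition to the ketone should form the C4a–C5 bond in preference to enolisation or ester attack; the alkoxide then lactonises onto the neighbouring acetate arm (γ-lactone), which singles out that ester as the future C7, and both new centres are erased in step 8 (any uncyclised hydroxy diester enters the same cation there).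

Step 8
Reactants: 16 methyl 3-[(4R,5R)-4-methyl-2-oxo-7a-[(3Z)-penta-1,3-dien-3-yl]-5-(prop-1-en-2-yl)octahydro-1-benzofuran-4-yl]propanoate
Product: 19 methyl 3-[(1R,2R)-7-acetoxy-5-ethenyl-1,6-dimethyl-2-(prop-1-en-2-yl)-1,2,3,4-tetrahydronaphthalen-1-yl]propanoate, via mixed anhydride 17 (not isolated), via cyclohexadienone 18 (not isolated)
Conditions: Ac2O, BF3·OEt2, Zn(OAc)2, CH2Cl2, 0 °C to rt
Reagents that add atoms: acetic anhydride, CC(=O)OC(C)=O
Why: BF3 ionises the tertiary allylic lactone C4a–O bond, and the resulting 2-vinyl-allyl cation equilibrates with the lactone and with the triene acids formed by loss of a ring proton, so the regiochemistry of that elimination is immaterial (acid-mediated funnel). The freed carboxyl group is activated by Ac2O/BF3 as mixed anhydride 17, whose acyl carbon C7 attacks the diene terminus C6 (6-endo closure, the only mode that gives a six-membered ring and a delocalised cation); proton loss gives cyclohexa-2,4-dienone 18, and O-acetylation of its enol delivers the arene as an irreversible sink. The closest known reaction type is the Stobbe-type cycloacylation of aryl- or dienyl-substituted but-3-enoic acids and their γ-lactones to naphthyl or phenyl acetates in Ac2O, with the dienylketene 6π-electrocyclisation as its thermal variant. Ring C is closed by forming the C6–C7 bond, and the vinyl (C5), methyl (C6), oxygen (C7) and hydrogen (C8) substituents are placed by the connectivity of 16 alone. No stereocentre is created, and the two temporary ring-fusion centres are destroyed. The selectivity needed is intramolecular acylation of the conjugated triene ahead of intermolecular acetylation or protonation of the isopropenyl and vinyl groups; the tether, the much higher nucleophilicity of the triene and the acetate-buffered medium in which the isopropenyl group was already generated unharmed in step 4 should secure it.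

Step 9
Reactants: 19 methyl 3-[(1R,2R)-7-acetoxy-5-ethenyl-1,6-dimethyl-2-(prop-1-en-2-yl)-1,2,3,4-tetrahydronaphthalen-1-yl]propanoate
Product: 21 trigonochinene C [methyl 3-[(1R,2R,4aR)-5-ethenyl-4a-hydroperoxy-1,6-dimethyl-7-oxo-2-(prop-1-en-2-yl)-1,2,3,4,4a,7-hexahydronaphthalen-1-yl]propanoate], via potassium phenolate 20 (not isolated)
Conditions: K2CO3, MeOH, 0 °C, Ar; then O2, rose bengal (2 mol%), visible light, −20 °C; AcOH quench
Reagents that add atoms: dioxygen (as singlet oxygen), O=O
Why: Methanolysis of the aryl acetate gives the phenolate, which should react with singlet oxygen (rose bengal sensitisation) at the para carbon C4a far faster than the isopropenyl or styrene units react in ene or [4+2] modes, and collapse of the adduct gives the para-hydroperoxy dienone; the C4a centre is set under substrate control, attack being expected anti to the pseudoaxial propanoate arm on C1 (syn to the C1 methyl group) to give the 4aR epimer, with the minor epimer removed by chromatography.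

**Compound list**

1 | (1S,5S)-(−)-verbenone [(1S,5S)-4,6,6-trimethylbicyclo[3.1.1]hept-3-en-2-one] | CC1=CC(=O)[C@H]2C[C@@H]1C2(C)C | starting material
2 | but-3-en-1-ylmagnesium bromide | C=CCC[Mg]Br | starting material
3 | trimethylsilyl enol ether of 4 (C2=C3 enol ether, configuration as in 4; not isolated) | C=CCC[C@@]1(C)C=C(O[Si](C)(C)C)[C@H]2C[C@@H]1C2(C)C | intermediate
4 | (1S,4S,5S)-4-(but-3-en-1-yl)-4,6,6-trimethylbicyclo[3.1.1]heptan-2-one (butenyl anti to the gem-dimethyl bridge) | C=CCC[C@@]1(C)CC(=O)[C@H]2C[C@@H]1C2(C)C | intermediate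
5 | allyl bromide (3-bromoprop-1-ene) | C=CCBr | starting material
6 | (1S,3R,4R,5R)-4-(but-3-en-1-yl)-4,6,6-trimethyl-3-(prop-2-en-1-yl)bicyclo[3.1.1]heptan-2-one (allyl anti to the bridge) | C=CCC[C@@]1(C)[C@@H](CC=C)C(=O)[C@H]2C[C@@H]1C2(C)C | intermediate
7 | methyl 3-[(1S,3R,4R,5R)-3-(2-methoxy-2-oxoethyl)-4,6,6-trimethyl-2-oxobicyclo[3.1.1]heptan-4-yl]propanoate | COC(=O)CC[C@@]1(C)[C@@H](CC(=O)OC)C(=O)[C@H]2C[C@@H]1C2(C)C | intermediate
8 | methyl 3-[(1R,2R,6R)-3-acetoxy-2-(2-methoxy-2-oxoethyl)-1-methyl-6-(prop-1-en-2-yl)cyclohex-3-en-1-yl]propanoate (not isolated) | COC(=O)CC[C@@]1(C)[C@@H](CC(=O)OC)C(OC(C)=O)=CC[C@@H]1C(C)=C | intermediate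
9 | methyl 3-[(1R,6R)-2-(2-methoxy-2-oxoethyl)-1-methyl-3-oxo-6-(prop-1-en-2-yl)cyclohexyl]propanoate (C2 epimers) | COC(=O)CC[C@@]1(C)C(CC(=O)OC)C(=O)CC[C@@H]1C(C)=C | intermediate
10 | (E)-but-2-enal (crotonaldehyde) | C/C=C/C=O | starting material
11 | (Z)-2-bromobut-2-enal | O=C/C(Br)=C/C | intermediate
12 | (3Z)-3-bromopenta-1,3-diene | C=C/C(Br)=C/C | intermediate
13 | (penta-1,3-dien-3-yl)lithium (lithium cis to the methyl group; not isolated) | C=C/C([Li])=C/C | intermediate
14 | dichloro(penta-1,3-dien-3-yl)cerium (not isolated) | C=C/C([Ce](Cl)Cl)=C/C | intermediate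
15 | dichlorocerium alkoxide of the tertiary alcohol from 9 and 14 (C2/C3 of the cyclohexane left open; not isolated) | COC(=O)CC[C@@]1(C)C(CC(=O)OC)C(O[Ce](Cl)Cl)(/C(C=C)=C\C)CC[C@@H]1C(C)=C | intermediate
16 | methyl 3-[(4R,5R)-4-methyl-2-oxo-7a-[(3Z)-penta-1,3-dien-3-yl]-5-(prop-1-en-2-yl)octahydro-1-benzofuran-4-yl]propanoate (cis ring fusion expected, C3a/C7a left open) | COC(=O)CC[C@@]1(C)C2CC(=O)OC2(/C(C=C)=C\C)CC[C@@H]1C(C)=C | intermediate
17 | acetic 2-[(5R,6R)-6-(3-methoxy-3-oxopropyl)-6-methyl-2-[(3Z)-penta-1,3-dien-3-yl]-5-(prop-1-en-2-yl)cyclohex-1-en-1-yl]acetic anhydride (not isolated) | COC(=O)CC[C@@]1(C)C(CC(=O)OC(C)=O)=C(/C(C=C)=C\C)CC[C@@H]1C(C)=C | intermediate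
18 | methyl 3-[(1R,2R)-5-ethenyl-1,6-dimethyl-7-oxo-2-(prop-1-en-2-yl)-1,2,3,4,7,8-hexahydronaphthalen-1-yl]propanoate (not isolated) | C=CC1=C(C)C(=O)CC2=C1CC[C@H](C(=C)C)[C@@]2(C)CCC(=O)OC | intermediate
19 | methyl 3-[(1R,2R)-7-acetoxy-5-ethenyl-1,6-dimethyl-2-(prop-1-en-2-yl)-1,2,3,4-tetrahydronaphthalen-1-yl]propanoate | C=Cc1c(C)c(OC(C)=O)cc2c1CC[C@H](C(=C)C)[C@@]2(C)CCC(=O)OC | intermediate
20 | potassium (7R,8R)-4-ethenyl-8-(3-methoxy-3-oxopropyl)-3,8-dimethyl-7-(prop-1-en-2-yl)-5,6,7,8-tetrahydronaphthalen-2-olate (not isolated) | C=Cc1c(C)c([O-])cc2c1CC[C@H](C(=C)C)[C@@]2(C)CCC(=O)OC.[K+] | intermediate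
21 | trigonochinene C, methyl 3-[(1R,2R,4aR)-5-ethenyl-4a-hydroperoxy-1,6-dimethyl-7-oxo-2-(prop-1-en-2-yl)-1,2,3,4,4a,7-hexahydronaphthalen-1-yl]propanoate | C=CC1=C(C)C(=O)C=C2[C@]1(OO)CC[C@H](C(=C)C)[C@@]2(C)CCC(=O)OC | target

**Step count and risks**

Total step count: 9. Longest linear sequence: 7 steps (steps 1–4 and 7–9); steps 5 and 6 make the dienyl bromide.

The three steps most likely to fail:

Step 8 (key step). The cationic triene could be acetylated or oligomerised intermolecularly, or the isopropenyl group protonated, faster than ring C closes. The fallback sets out from 16 and comes back at 19 and separates ionisation from ring closure under non-acidic conditions. Zerovalent palladium (Pd(PPh3)4, THF, 60 °C) would ionise the allylic lactone to a π-allylpalladium carboxylate, and β-hydride elimination (Tsuji–Trost-type diene formation) would give 2-[(5R,6R)-6-(3-methoxy-3-oxopropyl)-6-methyl-2-[(3Z)-penta-1,3-dien-3-yl]-5-(prop-1-en-2-yl)cyclohex-1-en-1-yl]acetic acid F1. Heating F1 with Ac2O and KOAc would close ring C through the mixed anhydride, the dienylketene and a 6π-electrocyclisation (classical Stobbe-type conditions) and return aryl acetate 19.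

Step 9. Singlet oxygen may attack the wrong face of the flat phenolate at C4a, or the isopropenyl group may be consumed by an ene oxidation at long reaction times. The fallback sets out from 19 and comes back to 19 and recycles instead of selecting. The reaction would be stopped at partial conversion, the separated 4aS epimer, methyl 3-[(1R,2R,4aS)-5-ethenyl-4a-hydroperoxy-1,6-dimethyl-7-oxo-2-(prop-1-en-2-yl)-1,2,3,4,4a,7-hexahydronaphthalen-1-yl]propanoate F2, would be reduced with Zn in AcOH/Ac2O (hydroperoxide to para-quinol, reductive rearomatisation, O-acetylation) to regenerate 19, and 19 would be resubmitted.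

Step 2. C-Allylation of the hindered enolate, flanked by the new quaternary carbon and shielded by the bridge, may stall while proton transfer or O-allylation takes over. The fallback sets out from 4 and comes back at 6 and replaces the SN2 step by an ion-pair recombination. The potassium enolate of 4 (KN(SiMe3)2, THF, −78 °C) would be O-acylated with allyl chloroformate to the allyl enol carbonate F3 [(1S,5R)-4-(but-3-en-1-yl)-4,6,6-trimethylbicyclo[3.1.1]hept-2-en-2-yl prop-2-en-1-yl carbonate], and Pd(PPh3)4 would trigger the decarboxylative Tsuji allylation, in which the π-allylpalladium/enolate pair recombines at C3 to give 6.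

**Further compounds**

F1 | step 8 | 2-[(5R,6R)-6-(3-methoxy-3-oxopropyl)-6-methyl-2-[(3Z)-penta-1,3-dien-3-yl]-5-(prop-1-en-2-yl)cyclohex-1-en-1-yl]acetic acid | COC(=O)CC[C@@]1(C)C(CC(=O)O)=C(/C(C=C)=C\C)CC[C@@H]1C(C)=C
F2 | step 9 | methyl 3-[(1R,2R,4aS)-5-ethenyl-4a-hydroperoxy-1,6-dimethyl-7-oxo-2-(prop-1-en-2-yl)-1,2,3,4,4a,7-hexahydronaphthalen-1-yl]propanoate | C=CC1=C(C)C(=O)C=C2[C@@]1(OO)CC[C@H](C(=C)C)[C@@]2(C)CCC(=O)OC
F3 | step 2 | (1S,5R)-4-(but-3-en-1-yl)-4,6,6-trimethylbicyclo[3.1.1]hept-2-en-2-yl prop-2-en-1-yl carbonate (butenyl anti to the bridge) | C=CCC[C@@]1(C)C=C(OC(=O)OCC=C)[C@H]2C[C@@H]1C2(C)C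
A1 | direct plan | 5,7-dimethoxy-1,6-dimethyl-3,4-dihydronaphthalen-2(1H)-one (racemic) | COc1c(C)c(OC)cc2c1CCC(=O)C2C
A2 | direct plan | (R)-6,8-dimethoxy-1,4a,7-trimethyl-4,4a,9,10-tetrahydrophenanthren-2(3H)-one | COc1c(C)c(OC)cc2c1CCC3=C(C)C(=O)CC[C@@]23C
A3 | direct plan | (4aR,10aS)-6,8-dimethoxy-1,1,4a,7-tetramethyl-3,4,4a,9,10,10a-hexahydrophenanthren-2(1H)-one | COc1c(C)c(OC)cc2c1CC[C@H]3[C@@]2(C)CCC(=O)C3(C)C
A4 | direct plan | methyl 3-[(1R,2R)-1,6-dimethyl-2-(prop-1-en-2-yl)-5-(trifluoromethylsulfonyloxy)-7-(triisopropylsilyloxy)-1,2,3,4-tetrahydronaphthalen-1-yl]propanoate | FC(F)(F)S(=O)(=O)Oc1c(C)c(O[Si](C(C)C)(C(C)C)C(C)C)cc2c1CC[C@H](C(=C)C)[C@@]2(C)CCC(=O)OC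
A5 | direct plan | methyl 3-[(1R,2R)-5-ethenyl-7-hydroxy-1,6-dimethyl-2-(prop-1-en-2-yl)-1,2,3,4-tetrahydronaphthalen-1-yl]propanoate | C=Cc1c(C)c(O)cc2c1CC[C@H](C(=C)C)[C@@]2(C)CCC(=O)OC
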